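I decided not to follow either flask through time, but to fold each into one ratio of two rates.

    electrophile + nucleophile → acid set free + target (k1 = 5.4 M⁻¹ h⁻¹)
    nucleophile + acid set free ⇌ protonated nucleophile, settled at all times (K2 = 1.2 × 10⁵ M⁻¹)
    acid set free + free base ⇌ salt of the base, settled at all times (K3 = 3.7 × 10⁵ M⁻¹)
    acid set free → by-product carried off (k4 = 0.079 h⁻¹)
    2 nucleophile → self-condensation product (k5 = 14 M⁻¹ h⁻¹)

- south-west: electrophile 15 mM; free base 1.20 equiv; protonated nucleophile 3.00 equiv; time 5.0 d
- north-west: electrophile 15 mM; free base 2.40 equiv; protonated nucleophile 3.00 equiv; time 5.0 d

1. part of the electrophile that has reacted at the end, south-west
2. part of the electrophile that has reacted at the end, north-west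
3. what raising the equivalents of free base from its lowest to its highest value here does to the part of the electrophile that has reacted (changes below 5 percentage points count as none) (no change / it rises / it falls)

The free base takes acid from the protonated nucleophile and so hands out nucleophile. A turn of the target step uses one nucleophile and sets free an acid that takes up a second, while a turn of self-condensation takes two, so either turn costs two of what the base gave. I therefore divided the self-condensation rate, k·c(nucleophile)², by the target rate, k·c(electrophile)·c(nucleophile), and set c(nucleophile) equal to the base charged. Time and c(electrophile) drop out, and what remains is the base equivalents times the ratio of the constants. This waste number 3.11 says how many self-condensation turns go for each target turn if the whole base charge stood as nucleophile. The ratio of the constants by itself is the selectivity factor of the two steps competing for nucleophile; the waste number is that ratio scaled by the base charge, and north-west has 6.22.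

I then let c(nucleophile) run down with c(electrophile) held at its charge. Summing the target's share gives the part reacted at the stall: 0.193, the ratio of the constants divided by two, times the natural logarithm of one plus the waste number. So I committed to south-west 27.3% and north-west 38.1%, and to a rise with more base. One number was not enough for the end, though. The acid leaves with a half-life of 0.37 d, shorter than the run, and each acid lost gives capacity back. So I took these values as floors, though holding c(electrophile) at its charge errs the other way.

The forecast gave 40% (32% to 48%) south-west, 50% (41% to 59%) north-west, and "it rises", holding that “much of the extra is lost to the second-order self-condensation”. Its values stand above my floors.

The flasks gave 42.0% south-west and 50.8% north-west, and with more free base it rises by 8.7 percentage points. South-west stands 15 points above its floor, yet short of full conversion because self-condensation and the limited time act together. Without self-condensation it reaches 69.1%, and after 50.0 d, ten times the time, 97.3%. The neighbour of south-west with 3.00 equiv of free base has a waste number of 7.78, which puts its floor at 41.9%, and that flask gave 55.9%.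

The rate constants come from no measurement; the flask was simulated.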